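**Retrosynthetic overview**
- The target comes from its tetra-O-benzyl ether by hydrogenolysis. Ring C is the only ring made in the route; ring A, the 2-phenyl ring and the four side-chain arenes are bought.
- The strategy rests on C4: it is an aryl ketone carbon on ring A, flanked by the C5 hydroxyl and by the O1–C2 ether. A salicylaldehyde carrying an O-(1-phenylvinyl) group therefore holds every atom of ring C, with C3–C4 as the only missing bond. An enantioselective rhodium-catalysed hydroacylation forms that bond, puts hydrogen on C2 and closes ring C.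
- The 1-phenylvinyl ether comes from E2 loss of HCl from a 2-chloro-1-phenylethyl ether, which is put on by Mitsunobu reaction before the ring becomes crowded.
- The C6–CH2 and C8–CH2 bonds come from a twofold Negishi coupling of the ring A 3,5-dibromide with a benzylic zinc chloride. That reagent comes from 5-bromosalicylaldehyde by borylation, sp2–sp3 Suzuki coupling, reduction and chlorination.

Key step: step 11

Assumption: (S)-2-chloro-1-phenylethanol and 2-(benzyloxy)benzyl bromide are bought; the carbinol stereocentre is erased in step 10 and is carried as one enantiomer only so that the chloro ether can also feed the fallback for the key step (racemic alcohol serves the main line equally).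

Step 1
Reactants: 1 2,4,6-trihydroxybenzaldehyde
Product: 2 2,6-dihydroxy-4-methoxybenzaldehyde
Conditions: MeI (1.0 equiv), K2CO3 (1.0 equiv), acetone, 0 °C to rt
Reagents that add atoms: iodomethane, CI
Why: Williamson O-methylation; the 4-OH is the most acidic hydroxyl and the only one not next to the formyl group (the 2- and 6-OH are tied up in hydrogen bonding to it), so one equivalent of base and MeI should alkylate it first.

Step 2
Reactants: 2 2,6-dihydroxy-4-methoxybenzaldehyde; 3 (S)-2-chloro-1-phenylethanol
Product: 4 (R)-2-(2-chloro-1-phenylethoxy)-6-hydroxy-4-methoxybenzaldehyde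
Conditions: PPh3, DIAD, THF, 0 °C to rt
Reagents that add atoms: none
Why: Mitsunobu etherification, which inverts the benzylic carbinol carbon ((S)-alcohol to (R)-ether); once one hydroxyl is etherified the other is locked in the hydrogen bond to the formyl oxygen, which should stop the reaction at the monoether.

Step 3
Reactants: 4 (R)-2-(2-chloro-1-phenylethoxy)-6-hydroxy-4-methoxybenzaldehyde
Product: 5 (R)-3,5-dibromo-2-(2-chloro-1-phenylethoxy)-6-hydroxy-4-methoxybenzaldehyde
Conditions: NBS (2.05 equiv), MeCN, 0 °C, dark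
Reagents that add atoms: N-bromosuccinimide, O=C1CCC(=O)N1Br
Why: Electrophilic aromatic bromination; C3 and C5 are the only free ring positions and each is ortho or para to all three oxygen substituents, while the ionic conditions in the dark spare the benzylic ether C–H.

Step 4
Reactants: 6 5-bromosalicylaldehyde
Product: 7 2-(benzyloxy)-5-bromobenzaldehyde
Conditions: BnBr, K2CO3, DMF, rt
Reagents that add atoms: benzyl bromide, BrCc1ccccc1
Why: Williamson ether synthesis on an acidic ortho-formyl phenol.

Step 5
Reactants: 7 2-(benzyloxy)-5-bromobenzaldehyde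
Product: 8 2-(benzyloxy)-5-(4,4,5,5-tetramethyl-1,3,2-dioxaborolan-2-yl)benzaldehyde
Conditions: B2pin2, Pd(dppf)Cl2 (3 mol%), KOAc, 1,4-dioxane, 90 °C
Reagents that add atoms: bis(pinacolato)diboron, CC1(C)OB(B2OC(C)(C)C(C)(C)O2)OC1(C)C
Why: Miyaura borylation of an aryl bromide, which tolerates the aldehyde and the benzyl ether.

Step 6
Reactants: 8 2-(benzyloxy)-5-(4,4,5,5-tetramethyl-1,3,2-dioxaborolan-2-yl)benzaldehyde; 9 2-(benzyloxy)benzyl bromide
Product: 10 2-(benzyloxy)-5-[2-(benzyloxy)benzyl]benzaldehyde
Conditions: Pd(PPh3)4 (5 mol%), K2CO3, DME/H2O, 80 °C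
Reagents that add atoms: none
Why: sp2–sp3 Suzuki–Miyaura coupling of an arylboronate with a benzylic bromide, a standard way to a diarylmethane that leaves the aldehyde untouched.

Step 7
Reactants: 10 2-(benzyloxy)-5-[2-(benzyloxy)benzyl]benzaldehyde
Product: 11 {2-(benzyloxy)-5-[2-(benzyloxy)benzyl]phenyl}methanol
Conditions: NaBH4, MeOH/THF, 0 °C
Reagents that add atoms: none
Why: Hydride reduction of an aryl aldehyde to the benzylic alcohol.

Step 8
Reactants: 11 {2-(benzyloxy)-5-[2-(benzyloxy)benzyl]phenyl}methanol
Product: 12 1-(benzyloxy)-4-[2-(benzyloxy)benzyl]-2-(chloromethyl)benzene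
Conditions: SOCl2 (1.2 equiv), DMF (cat.), CH2Cl2, 0 °C
Reagents that add atoms: thionyl chloride, O=S(Cl)Cl
Why: Chlorodehydroxylation of an electron-rich benzylic alcohol; the chloride is chosen over the bromide because it gives less homocoupling in the zinc insertion.

Step 9
Reactants: 12 1-(benzyloxy)-4-[2-(benzyloxy)benzyl]-2-(chloromethyl)benzene; 5 (R)-3,5-dibromo-2-(2-chloro-1-phenylethoxy)-6-hydroxy-4-methoxybenzaldehyde
Product: 14 (R)-3,5-bis{[2-(benzyloxy)-5-(2-(benzyloxy)benzyl)phenyl]methyl}-2-(2-chloro-1-phenylethoxy)-6-hydroxy-4-methoxybenzaldehyde, via benzylic zinc chloride 13 (not isolated)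
Conditions: 12 (3.2 equiv), Zn dust, LiCl, THF, 25 °C; solution of 13 decanted from Zn and added over 1 h to 5, Pd(OAc)2 (5 mol%), SPhos (10 mol%), THF, 25 to 50 °C
Reagents that add atoms: zinc, [Zn] (ends in intermediate 13, not in 14)
Why: LiCl-promoted zinc insertion followed by a twofold Negishi sp2–sp3 coupling; the Pd(OAc)2/SPhos system couples hindered, electron-rich aryl bromides faster than a benzylic zinc chloride is protonated by a phenol or adds to a chelated, di-ortho-substituted aldehyde, and the primary alkyl chloride is inert once free zinc is removed.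

Step 10
Reactants: 14 (R)-3,5-bis{[2-(benzyloxy)-5-(2-(benzyloxy)benzyl)phenyl]methyl}-2-(2-chloro-1-phenylethoxy)-6-hydroxy-4-methoxybenzaldehyde
Product: 15 3,5-bis{[2-(benzyloxy)-5-(2-(benzyloxy)benzyl)phenyl]methyl}-2-hydroxy-4-methoxy-6-[(1-phenylethenyl)oxy]benzaldehyde
Conditions: KOtBu (3 equiv), THF, 0 °C to rt; pH 7 buffer work-up; Et3N-deactivated silica
Reagents that add atoms: none
Why: E2 dehydrochlorination of a β-chloro ether, the classical route to aryl vinyl ethers; the only β-hydrogen is the benzylic O–CH(Ph) hydrogen, so only the 1-phenylvinyl ether can form (the carbinol stereocentre is erased), and the non-enolisable formyl group is shielded as its chelated phenoxide.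

Step 11
Reactants: 15 3,5-bis{[2-(benzyloxy)-5-(2-(benzyloxy)benzyl)phenyl]methyl}-2-hydroxy-4-methoxy-6-[(1-phenylethenyl)oxy]benzaldehyde
Product: 16 (2S)-6,8-bis{[2-(benzyloxy)-5-(2-(benzyloxy)benzyl)phenyl]methyl}-5-hydroxy-7-methoxy-2-phenylchroman-4-one
Conditions: [Rh(cod)Cl]2 (5 mol%), DTBM-SEGPHOS (10 mol%, enantiomer chosen for the C2 configuration of 16), NaB[3,5-(CF3)2C6H3]4 (10 mol%), 2,6-di-tert-butylpyridine (10 mol%), 4 Å MS, 1,4-dioxane, 60 °C
Reagents that add atoms: none
Why: Proposed new method: the cationic bisphosphine complex of monovalent rhodium should insert into the formyl C–H bond of 15 to give an acyl hydride of trivalent rhodium, in which the free hydroxyl (the later 5-OH) hydrogen-bonds the acyl oxygen and so holds the metal on the side of the enol ether, whose oxygen and alkene can bind it; the hydride then adds to the oxygen-bearing alkene carbon (C2) with rhodium going to the terminal CH2, and C–C reductive elimination from the seven-membered acyl alkyl rhodacycle forms C3–C4. The closest known reaction types are the rhodium-catalysed enantioselective intramolecular hydroacylation of 1,1-disubstituted alkenes in ortho-allylbenzaldehydes and N-(1-arylvinyl)indole-2-carbaldehydes, which also joins the acyl carbon to the unsubstituted alkene terminus, and the ether-chelated hydroacylation of 2-(alkenyloxy)benzaldehydes; a 1-arylvinyl ether of a salicylaldehyde has not been used as the alkene. Ring C is closed in a formally 6-endo-trig mode. The C2 stereocentre arises in the hydride insertion and is controlled by the chiral ligand alone, since 15 is achiral; whichever ligand antipode delivers the (S)-product is used. The step needs hydride delivery to C2 and not to the CH2 terminus, which would end in a 2-methyl-2-phenylbenzofuran-3-one, and it needs insertion to outrun decarbonylation: the polarity of the enol ether, the preference of rhodium for the primary carbon and the difficulty of reductive elimination to a quaternary centre should secure the first, and the two ortho substituents of the formyl group together with the neighbouring alkene the second. The hindered pyridine and the sieves are there to keep traces of acid and water from hydrolysing the enol ether.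

Step 12
Reactants: 16 (2S)-6,8-bis{[2-(benzyloxy)-5-(2-(benzyloxy)benzyl)phenyl]methyl}-5-hydroxy-7-methoxy-2-phenylchroman-4-one
Product: 17 (2S)-5-hydroxy-6,8-bis{[2-hydroxy-5-(2-hydroxybenzyl)phenyl]methyl}-7-methoxy-2-phenylchroman-4-one, 5''-(2''''-hydroxybenzyl)uvarinol
Conditions: H2 (1 atm), Pd/C (10%), EtOAc/MeOH, rt
Reagents that add atoms: none
Why: Hydrogenolysis of the four aryl benzyl ethers; at 1 atm and rt the diarylmethane CH2 groups, the hydrogen-bonded C4 ketone and the C2–O1 bond should survive if the reaction is stopped after uptake of four equivalents, and the neutral medium does not open ring C, so C2 keeps its configuration.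

**Compound list**
1 | 2,4,6-trihydroxybenzaldehyde | O=Cc1c(O)cc(O)cc1O | starting material
2 | 2,6-dihydroxy-4-methoxybenzaldehyde | COc1cc(O)c(C=O)c(O)c1 | intermediate
3 | (S)-2-chloro-1-phenylethanol | O[C@@H](c1ccccc1)CCl | starting material
4 | (R)-2-(2-chloro-1-phenylethoxy)-6-hydroxy-4-methoxybenzaldehyde | COc1cc(O)c(C=O)c(O[C@H](c2ccccc2)CCl)c1 | intermediate
5 | (R)-3,5-dibromo-2-(2-chloro-1-phenylethoxy)-6-hydroxy-4-methoxybenzaldehyde | COc1c(Br)c(O)c(C=O)c(O[C@H](c2ccccc2)CCl)c1Br | intermediate
6 | 5-bromosalicylaldehyde | O=Cc1cc(Br)ccc1O | starting material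
7 | 2-(benzyloxy)-5-bromobenzaldehyde | O=Cc1cc(Br)ccc1OCc1ccccc1 | intermediate
8 | 2-(benzyloxy)-5-(4,4,5,5-tetramethyl-1,3,2-dioxaborolan-2-yl)benzaldehyde | O=Cc1cc(B2OC(C)(C)C(C)(C)O2)ccc1OCc1ccccc1 | intermediate
9 | 2-(benzyloxy)benzyl bromide | BrCc1ccccc1OCc1ccccc1 | starting material
10 | 2-(benzyloxy)-5-[2-(benzyloxy)benzyl]benzaldehyde | O=Cc1cc(Cc2ccccc2OCc2ccccc2)ccc1OCc1ccccc1 | intermediate
11 | {2-(benzyloxy)-5-[2-(benzyloxy)benzyl]phenyl}methanol | OCc1cc(Cc2ccccc2OCc2ccccc2)ccc1OCc1ccccc1 | intermediate
12 | 1-(benzyloxy)-4-[2-(benzyloxy)benzyl]-2-(chloromethyl)benzene | ClCc1cc(Cc2ccccc2OCc2ccccc2)ccc1OCc1ccccc1 | intermediate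
13 | {[2-(benzyloxy)-5-(2-(benzyloxy)benzyl)phenyl]methyl}zinc chloride (benzylic zinc chloride, LiCl-complexed in THF, not isolated) | Cl[Zn]Cc1cc(Cc2ccccc2OCc2ccccc2)ccc1OCc1ccccc1 | intermediate
14 | (R)-3,5-bis{[2-(benzyloxy)-5-(2-(benzyloxy)benzyl)phenyl]methyl}-2-(2-chloro-1-phenylethoxy)-6-hydroxy-4-methoxybenzaldehyde | COc1c(Cc2cc(Cc3ccccc3OCc3ccccc3)ccc2OCc2ccccc2)c(O)c(C=O)c(O[C@H](c2ccccc2)CCl)c1Cc1cc(Cc2ccccc2OCc2ccccc2)ccc1OCc1ccccc1 | intermediate
15 | 3,5-bis{[2-(benzyloxy)-5-(2-(benzyloxy)benzyl)phenyl]methyl}-2-hydroxy-4-methoxy-6-[(1-phenylethenyl)oxy]benzaldehyde | COc1c(Cc2cc(Cc3ccccc3OCc3ccccc3)ccc2OCc2ccccc2)c(O)c(C=O)c(OC(=C)c2ccccc2)c1Cc1cc(Cc2ccccc2OCc2ccccc2)ccc1OCc1ccccc1 | intermediate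
16 | (2S)-6,8-bis{[2-(benzyloxy)-5-(2-(benzyloxy)benzyl)phenyl]methyl}-5-hydroxy-7-methoxy-2-phenylchroman-4-one | COc1c(Cc2cc(Cc3ccccc3OCc3ccccc3)ccc2OCc2ccccc2)c(O)c2c(c1Cc1cc(Cc3ccccc3OCc3ccccc3)ccc1OCc1ccccc1)O[C@H](c1ccccc1)CC2=O | intermediate
17 | (2S)-5-hydroxy-6,8-bis{[2-hydroxy-5-(2-hydroxybenzyl)phenyl]methyl}-7-methoxy-2-phenylchroman-4-one, 5''-(2''''-hydroxybenzyl)uvarinol | COc1c(Cc2cc(Cc3ccccc3O)ccc2O)c(O)c2c(c1Cc1cc(Cc3ccccc3O)ccc1O)O[C@H](c1ccccc1)CC2=O | target

Total step count: 12. Longest linear sequence: 9 steps (steps 4 to 8, then 9 to 12).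

**Steps most likely to fail**

1. Step 11. The acyl rhodium hydride may lose CO before the alkene inserts, the hydride may go to the CH2 terminus and close a five-membered ring, facial selectivity may be poor, or traces of acid may hydrolyse the enol ether. The fallback uses known chemistry and takes C2 from the chiral pool; it sets out from 14, whose carbinol carbon already has the arrangement needed at C2, and comes back at 16. Finkelstein exchange (NaI, butanone, reflux) should give (R)-3,5-bis{[2-(benzyloxy)-5-(2-(benzyloxy)benzyl)phenyl]methyl}-2-hydroxy-6-(2-iodo-1-phenylethoxy)-4-methoxybenzaldehyde F1. A thiazolium-derived N-heterocyclic carbene (3-benzyl-5-(2-hydroxyethyl)-4-methylthiazolium chloride, K2CO3, toluene, 60 to 80 °C) then turns the formyl group into its Breslow intermediate, which displaces the primary iodide in a 6-exo-tet closure and so forms C3–C4, giving 16. This is the carbene-catalysed intramolecular nucleophilic acylation of an alkyl halide, known for chroman-4-ones. The stereocentre is not touched in the ring closure, so its purity then rests on the inversion in step 2 and on keeping the base mild, since a flavanone can open to the chalcone under strong base.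

2. Step 9. The zinc reagent may be protonated by the acidic phenol or add to the formyl group, the second coupling may stall at the crowded positions beside the methoxy group, or bromine may be lost reductively. The fallback replaces the organozinc by an organoboron nucleophile, which is neither basic toward the phenol nor nucleophilic toward the aldehyde; it sets out from 12 and 5 and comes back at 14. Chloride 12 is borylated (B2pin2, Pd2(dba)3, P(4-MeOC6H4)3, KOAc, toluene, 50 °C) to 2-{[2-(benzyloxy)-5-(2-(benzyloxy)benzyl)phenyl]methyl}-4,4,5,5-tetramethyl-1,3,2-dioxaborolane F2. F2 is then coupled twice with 5 under aqueous Suzuki–Miyaura conditions (Pd(OAc)2, SPhos, K3PO4, toluene/H2O, 80 °C) to give 14.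

3. Step 10. tert-Butoxide may substitute the chloride instead of eliminating, the base may attack the formyl group, or the enol ether may hydrolyse to the phenol and acetophenone during work-up. The fallback forms the aryl–O–vinyl bond by copper-mediated oxidative coupling (Chan–Lam O-alkenylation) instead of Mitsunobu reaction and elimination; it sets out from 2 and comes back at 15. NBS (2 equiv, MeCN, 0 °C) gives 3,5-dibromo-2,6-dihydroxy-4-methoxybenzaldehyde F3. Twofold Negishi coupling with 13 under the conditions of step 9 gives 3,5-bis{[2-(benzyloxy)-5-(2-(benzyloxy)benzyl)phenyl]methyl}-2,6-dihydroxy-4-methoxybenzaldehyde F4. Cu(OAc)2, pyridine, 4 Å MS and air in CH2Cl2 with 4,4,5,5-tetramethyl-2-(1-phenylvinyl)-1,3,2-dioxaborolane (C=C(B1OC(C)(C)C(C)(C)O1)c1ccccc1) should then vinylate one of the two equivalent hydroxyls to give 15; the second hydroxyl is held in the hydrogen bond to the formyl group.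

**Further compounds**
F1 | step 11 | (R)-3,5-bis{[2-(benzyloxy)-5-(2-(benzyloxy)benzyl)phenyl]methyl}-2-hydroxy-6-(2-iodo-1-phenylethoxy)-4-methoxybenzaldehyde | COc1c(Cc2cc(Cc3ccccc3OCc3ccccc3)ccc2OCc2ccccc2)c(O)c(C=O)c(O[C@H](c2ccccc2)CI)c1Cc1cc(Cc2ccccc2OCc2ccccc2)ccc1OCc1ccccc1
F2 | step 9 | 2-{[2-(benzyloxy)-5-(2-(benzyloxy)benzyl)phenyl]methyl}-4,4,5,5-tetramethyl-1,3,2-dioxaborolane | CC1(C)OB(Cc2cc(Cc3ccccc3OCc3ccccc3)ccc2OCc2ccccc2)OC1(C)C
F3 | step 10 | 3,5-dibromo-2,6-dihydroxy-4-methoxybenzaldehyde | COc1c(Br)c(O)c(C=O)c(O)c1Br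
F4 | step 10 | 3,5-bis{[2-(benzyloxy)-5-(2-(benzyloxy)benzyl)phenyl]methyl}-2,6-dihydroxy-4-methoxybenzaldehyde | COc1c(Cc2cc(Cc3ccccc3OCc3ccccc3)ccc2OCc2ccccc2)c(O)c(C=O)c(O)c1Cc1cc(Cc2ccccc2OCc2ccccc2)ccc1OCc1ccccc1
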